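(The data were computed with made-up constants; noise was put on by code.)

3 questions hang on this flask, a racemic substrate pair worked by a single-handed catalyst, with the partner consumed as it turns over.

| flask | left-handed substrate | right-handed substrate | partner | precatalyst | remark | time |
|---|---|---|---|---|---|---|
| Thursday's | 0.10 M | 0.10 M | 4 equiv | 0.2 mol% | run made earlier |  |
| Sunday's | 0.16 M | 0.16 M | 4 equiv | 0.2 mol% | run made earlier |  |
| Wednesday's | 0.074 M | 0.074 M | 4 equiv | 0.1 mol% | run made earlier |  |
| flask | 0.074 M | 0.074 M | 4.00 equiv | 0.2 mol% |  | 15 h |

| run | time / h | left-handed product / % | right-handed product / % | left-handed substrate / % |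
|---|---|---|---|---|
| Thursday's | 1.00 | 27.9 | 10.3 | 29.5 |
| Thursday's | 2.00 | 45.0 | 15.8 | 18.3 |
| Thursday's | 5.00 | 64.0 | 23.3 | 6.7 |
| Thursday's | 12.0 | 71.7 | 25.3 | 1.7 |
| Sunday's | 1.00 | 44.7 | 17.4 | 17.5 |
| Sunday's | 2.00 | 59.9 | 23.1 | 7.6 |
| Sunday's | 5.00 | 70.6 | 27.0 | 1.6 |
| Sunday's | 12.0 | 72.0 | 28.4 | 0 |
| Wednesday's | 1.50 | 19.9 | 7.3 | 36.0 |
| Wednesday's | 4.00 | 40.0 | 14.4 | 22.6 |
| Wednesday's | 8.00 | 51.5 | 17.8 | 14.9 |
| Wednesday's | 12.0 | 55.4 | 19.8 | 12.1 |

(readings scatter by 0.3 percentage points)

1. excess of left-handed product over right-handed product in the product at 20 min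
2. excess of left-handed product over right-handed product in the product at 15 h
3. part of the left-handed substrate and right-handed substrate charged together that has reacted at 15 h

- catalyst is single-handed; left-handed substrate and right-handed substrate are mirror images of each other, charged as a racemate, each of them at the stated concentration
- on the list of suspects stand: partner + catalyst + left-handed substrate -> catalyst + left-handed product; partner + catalyst + right-handed substrate -> catalyst + right-handed product; left-handed substrate <-> right-handed substrate; partner + precatalyst -> catalyst + spent reagent; catalyst <-> dormant form; 2 catalyst <-> resting dimer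
- an excess is the difference of the two amounts in percent of their sum
- an excess is below zero if the other one leads

Wednesday's run makes 1500 turnovers per precatalyst by 12.0 h, with half this flask's loading. This flask needs 1000 to use up both substrates, yet I don't expect it to finish.

Turnovers are the wrong count here, so I count lifetimes, as for pseudo-first-order decay. Between 1.00 h readings, Sunday's count is 2.02 times Thursday's, and concentration times its square root gives 2.02. At 12.0 h, Wednesday over Thursday reads 0.398. First order in partner and half order in catalyst gives 0.450, whole order in catalyst 0.274. The reading matches neither order, so I take the gain from the readings themselves: with concentration scaled out as above, Thursday's count over Wednesday's at 12.0 h says twice the loading buys 1.60 times the lifetimes.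

Scaling Thursday's count at 12.0 h and adding Wednesday's late pace, multiplied by that gain, for the remaining hours, my count for this flask at 15 h, the natural logarithm of substrate charged over substrate left, is 2.49. That means 91.7% reacted. Wednesday's substrates read 12.1% and, by difference, 12.7%, so I take Wednesday's product excess, 47.3%, for both times.

The forecast says 48%, 47.5% and 90%, holding that “racemisation is fast compared with reaction”.

The flask gives 49.1%, 48.1% and 91.5%, which is 2.47 lifetimes against my 2.49. At 15.0 h the dormant form holds 90.5% of the catalyst charged.

    partner + catalyst + left-handed substrate → catalyst + left-handed product (k = 23.0 L² mol⁻² s⁻¹)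
    partner + catalyst + right-handed substrate → catalyst + right-handed product (k = 7.70 L² mol⁻² s⁻¹)
    left-handed substrate ⇌ right-handed substrate (k = 7.70 × 10⁻⁴ s⁻¹)
    partner + precatalyst → catalyst + spent reagent (k = 0.00190 L mol⁻¹ s⁻¹)
    catalyst ⇌ dormant form (K = 31.0, k = 2.00 × 10⁻⁴ s⁻¹)
    2 catalyst ⇌ resting dimer, settled at all times (K = 76000 L mol⁻¹)

With 6.80 equiv of partner, the count scales to 4.23 lifetimes, or 98.5% reacted. The computed neighbour reaches 99.2%.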